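**Retrosynthetic overview**

- 30 ⇒ 29: one acid hydrolysis frees the three phenols (MOM ethers) and the 3-OH (mixed ketal). All rings and both stereocentres are already in place.
- 29 ⇒ 14 + 24: ring C is closed last, in one operation (O1–C8a and C4–C4a), by annulating the ring A aryne 26 (triple bond C4a≡C8a) with the four-atom chain O1–C2–C3–C4 of 24.
- Enabling feature: in ring A the two carbons to be bonded are neighbours. C4a sits beside the C5 oxygen and C8a beside the C8 prenyl CH2, so C5–O polarises the aryne (oxygen to C8a, carbanion at C4a). In ring C the chain O1–C2–C3–C4 is an anti-2,3-dihydroxy acid whose C4 can be offered as a lactone carbonyl.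
- 24 ⇒ 19 + 20: anti-glycolate aldol on a butane-2,3-diacetal dioxanone. This temporary ring is chiral auxiliary, 3-O protection and acyl activator at once, and the aldol sets C2 and C3.
- 14 ⇒ 1: ring A is bought (resorcinol) and filled by ortho metalation/prenylation, C–H borylation/oxidation and two carbamate-directed metalations. Ring order: A and B bought, temporary dioxanone, then C.

Key step: step 14

Remark: flavonoid numbering (O1, C2, C3, C4, C4a, C5–C8, C8a) is used for rings A and C. Prenyl = 3-methylbut-2-en-1-yl, MOM = CH2OCH3. The (2R,3R)-trans target corresponds to an anti-(2R,3R)-2,3-dihydroxy acid. Compound 20 is taken as a catalogue compound.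

**Step 1**
Reactants: 1 resorcinol
Product: 2 1,3-bis(methoxymethoxy)benzene
Conditions: MOMCl (2.5 equiv), i-Pr2NEt (3 equiv), CH2Cl2, 0 °C → rt
Reagents that add atoms: chloromethyl methyl ether (MOMCl), COCCl
Why: Standard O-alkylation of both phenols gives the bis-MOM ether, whose groups later direct metalation and fall in the final acid step.

**Step 2**
Reactants: 2 1,3-bis(methoxymethoxy)benzene
Product: 4 1,3-bis(methoxymethoxy)-2-(3-methylbut-2-en-1-yl)benzene, via aryllithium 3 (not isolated)
Conditions: n-BuLi (1.1 equiv), THF, 0 °C → rt, 1 h; prenyl bromide (1.2 equiv), −78 °C → rt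
Reagents that add atoms: prenyl bromide (1-bromo-3-methylbut-2-ene), CC(C)=CCBr
Why: Directed ortho metalation takes place between the two cooperating OMOM groups and the aryllithium is alkylated at the primary carbon of prenyl bromide (SN2), a sequence with close precedent for 2-prenylresorcinol ethers.

**Step 3**
Reactants: 4 1,3-bis(methoxymethoxy)-2-(3-methylbut-2-en-1-yl)benzene
Product: 6 3,5-bis(methoxymethoxy)-4-(3-methylbut-2-en-1-yl)phenol, via aryl boronate 5 (not isolated)
Conditions: [Ir(OMe)(cod)]2 (1.5 mol %), 4,4'-di-tert-butyl-2,2'-bipyridine (3 mol %), B2pin2 (0.6 equiv), THF, 65 °C; then 30% H2O2, aq NaOH, 0 °C → rt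
Reagents that add atoms: hydrogen peroxide, OO; bis(pinacolato)diboron, CC1(C)OB(OC1(C)C)B1OC(C)(C)C(C)(C)O1 (its boron unit stays only in 5)
Why: Sterically controlled iridium-catalysed C–H borylation can reach only the one ring hydrogen without an ortho substituent (para to the prenyl group), and alkaline peroxide then turns C–B into C–OH without touching the unactivated trisubstituted alkene.

**Step 4**
Reactants: 6 3,5-bis(methoxymethoxy)-4-(3-methylbut-2-en-1-yl)phenol
Product: 7 3,5-bis(methoxymethoxy)-4-(3-methylbut-2-en-1-yl)phenyl N,N-diethylcarbamate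
Conditions: ClC(O)NEt2 (1.3 equiv), K2CO3 (2 equiv), MeCN, reflux
Reagents that add atoms: N,N-diethylcarbamoyl chloride, CCN(CC)C(=O)Cl
Why: O-carbamoylation installs the strongest oxygen-based director for ortho metalation on the oxygen that will later leave as triflate.

**Step 5**
Reactants: 7 3,5-bis(methoxymethoxy)-4-(3-methylbut-2-en-1-yl)phenyl N,N-diethylcarbamate
Product: 9 3,5-bis(methoxymethoxy)-4-(3-methylbut-2-en-1-yl)-2-(trimethylsilyl)phenyl N,N-diethylcarbamate, via aryllithium 8 (not isolated)
Conditions: s-BuLi (1.2 equiv), TMEDA (1.2 equiv), THF, −78 °C, 1 h; TMSCl (1.5 equiv), −78 °C → rt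
Reagents that add atoms: chlorotrimethylsilane, C[Si](C)(C)Cl
Why: Directed ortho metalation occurs at one of the two equivalent positions flanked by carbamate and OMOM, −78 °C suppresses the anionic ortho-Fries shift, and TMSCl traps the anion.

**Step 6**
Reactants: 9 3,5-bis(methoxymethoxy)-4-(3-methylbut-2-en-1-yl)-2-(trimethylsilyl)phenyl N,N-diethylcarbamate
Product: 12 3,5-bis(methoxymethoxy)-2,4-bis(3-methylbut-2-en-1-yl)-6-(trimethylsilyl)phenyl N,N-diethylcarbamate, via aryllithium 10 (not isolated), via arylcopper 11 (not isolated)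
Conditions: s-BuLi (1.3 equiv), TMEDA (1.3 equiv), THF, −78 °C, 1 h; CuBr·SMe2 (1.3 equiv), −78 °C; prenyl bromide (2 equiv), −78 → 0 °C
Reagents that add atoms: prenyl bromide (1-bromo-3-methylbut-2-ene), CC(C)=CCBr
Why: The last ring hydrogen again lies between carbamate and OMOM and should be removed kinetically faster than the allylic-benzylic CH2 of the resident prenyl group (flanked only by OMOM groups), while transmetalation to copper blocks the anionic ortho-Fries shift and gives the linear prenyl arene.

**Step 7**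
Reactants: 12 3,5-bis(methoxymethoxy)-2,4-bis(3-methylbut-2-en-1-yl)-6-(trimethylsilyl)phenyl N,N-diethylcarbamate
Product: 13 3,5-bis(methoxymethoxy)-2,4-bis(3-methylbut-2-en-1-yl)-6-(trimethylsilyl)phenol
Conditions: LiAlH4 (3 equiv), THF, 0 °C → reflux; H2O/aq NaOH work-up
Reagents that add atoms: none
Why: Hydride attack on the carbamate carbonyl expels the hindered phenoxide (reductive carbamate cleavage) and leaves aryl–Si, MOM and alkene groups untouched.

**Step 8**
Reactants: 13 3,5-bis(methoxymethoxy)-2,4-bis(3-methylbut-2-en-1-yl)-6-(trimethylsilyl)phenol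
Product: 14 3,5-bis(methoxymethoxy)-2,4-bis(3-methylbut-2-en-1-yl)-6-(trimethylsilyl)phenyl trifluoromethanesulfonate
Conditions: Tf2O (1.2 equiv), pyridine (3 equiv), CH2Cl2, 0 °C
Reagents that add atoms: trifluoromethanesulfonic anhydride, O=S(=O)(OS(=O)(=O)C(F)(F)F)C(F)(F)F
Why: O-triflation of an o-silylphenol is the standard last step to an o-silylaryl triflate for Kobayashi aryne generation.

**Step 9**
Reactants: 15 (S)-3-chloropropane-1,2-diol
Product: 16 (2S,3S,5S)-5-(chloromethyl)-2,3-dimethoxy-2,3-dimethyl-1,4-dioxane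
Conditions: butane-2,3-dione (1.2 equiv), HC(OMe)3 (3 equiv), camphorsulfonic acid (5 mol %), MeOH, reflux
Reagents that add atoms: butane-2,3-dione, CC(=O)C(C)=O; trimethyl orthoformate, COC(OC)OC
Why: Butane-2,3-diacetal formation under thermodynamic control places both methoxy groups axial (two anomeric effects) and CH2Cl equatorial, so the single stereocentre of 15 fixes both new acetal centres as S.

**Step 10**
Reactants: 16 (2S,3S,5S)-5-(chloromethyl)-2,3-dimethoxy-2,3-dimethyl-1,4-dioxane
Product: 17 (2S,3S)-2,3-dimethoxy-2,3-dimethyl-5-methylidene-1,4-dioxane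
Conditions: KOt-Bu (2 equiv), THF, reflux
Reagents that add atoms: none
Why: E2 dehydrochlorination gives the exocyclic enol ether, erasing the original stereocentre while the chirality stays stored in the two acetal carbons.

**Step 11**
Reactants: 17 (2S,3S)-2,3-dimethoxy-2,3-dimethyl-5-methylidene-1,4-dioxane
Product: 19 (5S,6S)-5,6-dimethoxy-5,6-dimethyl-1,4-dioxan-2-one, via ozonide 18 (not isolated)
Conditions: O3, CH2Cl2, −78 °C; Me2S, −78 °C → rt
Reagents that add atoms: ozone, [O-][O+]=O
Why: Ozonolysis of the electron-rich 1,1-disubstituted enol ether followed by reductive work-up gives the lactone without touching the acetal centres.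

**Step 12**
Reactants: 19 (5S,6S)-5,6-dimethoxy-5,6-dimethyl-1,4-dioxan-2-one; 20 4-(methoxymethoxy)benzaldehyde
Product: 23 (3R,5S,6S)-3-{(R)-hydroxy[4-(methoxymethoxy)phenyl]methyl}-5,6-dimethoxy-5,6-dimethyl-1,4-dioxan-2-one, via lithium enolate 21 (not isolated), via lithium aldolate 22 (not isolated)
Conditions: LiN(SiMe3)2 (1.05 equiv), THF, −78 °C, 15 min; 20 (1.2 equiv), −78 °C, 15 min; AcOH, −78 °C; major adduct purified by recrystallisation
Reagents that add atoms: none
Why: In this lithium enolate aldol of a butane-2,3-diacetal glycolate (a reaction type known to give anti adducts with aromatic aldehydes), the ring fixes the E(O)-enolate, which through a Zimmerman–Traxler chair gives the anti relation (carbinol carbon R), and the axial methoxy group at C5, 1,3-diaxial to C3, blocks one face so that the aldehyde is taken up on the other and C3 becomes R with the side chain equatorial.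

**Step 13**
Reactants: 23 (3R,5S,6S)-3-{(R)-hydroxy[4-(methoxymethoxy)phenyl]methyl}-5,6-dimethoxy-5,6-dimethyl-1,4-dioxan-2-one
Product: 24 (3R,5S,6S)-5,6-dimethoxy-3-{(R)-[4-(methoxymethoxy)phenyl][(trimethylsilyl)oxy]methyl}-5,6-dimethyl-1,4-dioxan-2-one
Conditions: TMSCl (1.5 equiv), imidazole (2.5 equiv), CH2Cl2, 0 °C
Reagents that add atoms: chlorotrimethylsilane, C[Si](C)(C)Cl
Why: Mild silylation of the secondary alcohol stores the aldol in a form safe from retro-aldol cleavage and removes the only acidic proton of the annulation partner.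

**Step 14**
Reactants: 14 3,5-bis(methoxymethoxy)-2,4-bis(3-methylbut-2-en-1-yl)-6-(trimethylsilyl)phenyl trifluoromethanesulfonate; 24 (3R,5S,6S)-5,6-dimethoxy-3-{(R)-[4-(methoxymethoxy)phenyl][(trimethylsilyl)oxy]methyl}-5,6-dimethyl-1,4-dioxan-2-one
Product: 29 (2R,3R)-3-{[(2S)-2-methoxy-3-oxobutan-2-yl]oxy}-5,7-bis(methoxymethoxy)-2-[4-(methoxymethoxy)phenyl]-6,8-bis(3-methylbut-2-en-1-yl)chroman-4-one, via potassium alkoxide 25 (not isolated), via aryne 26 (not isolated), via aryl anion 27 (not isolated), via hemiketal alkoxide 28 (not isolated)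
Conditions: 24 (1.0 equiv), 14 (1.2 equiv), spray-dried KF (1.3 equiv), THF, 0 °C; 18-crown-6 (1.3 equiv) in THF added over 2 h; 0 °C → rt; pH 7 buffer
Reagents that add atoms: none
Why: Proposed new method: fluoride removes the O–SiMe3 group of 24 (alkoxide 25) and the C–SiMe3 group of 14 (loss of triflate, aryne 26), 25 adds through oxygen to C8a, the C4a carbanion 27 attacks the lactone carbonyl, and the tetrahedral adduct opens the dioxanone to hemiketal alkoxide 28, which sheds methoxide and leaves the 3-O ketal of 29. The closest known reaction types are the fluoride-induced annulation of o-silylaryl triflates with methyl salicylates to xanthones (O-arylation followed by acyl capture of the aryl anion) and the insertion of arynes into the N–C(O) bond of β-lactams, but an aliphatic β-oxy lactone has not been shown as the partner. Ring C closes by 6-exo-trig attack of the aryl carbanion on C4, favoured by the short tether and by the high electrophilicity of a six-membered lactone whose leaving oxygen sits on an acetal carbon. No stereocentre is created: C2 and C3 come unchanged from 24 because no bond at either carbon is broken, and the trans (diequatorial) arrangement is also the more stable one at the enolisable C3. The regioselectivity needed is set by the groups beside the triple bond: the inductively withdrawing C5–OMOM distorts the aryne so that the nucleophile enters at the remote C8a and the charge builds up at C4a next to oxygen, whereas the C8 prenyl CH2 is electronically almost neutral and only a moderate steric brake. The chemoselectivity needed (acyl capture before protonation, aryne capture before retro-aldol cleavage) is secured by the proton-free silyl ether form of the nucleophile, by metering the crown ether so that little free alkoxide is present at any time, and by the expelled methoxide serving as the second desilylating anion, so that about one equivalent of KF suffices and no strong base stays with 29.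

**Step 15**
Reactants: 29 (2R,3R)-3-{[(2S)-2-methoxy-3-oxobutan-2-yl]oxy}-5,7-bis(methoxymethoxy)-2-[4-(methoxymethoxy)phenyl]-6,8-bis(3-methylbut-2-en-1-yl)chroman-4-one
Product: 30 (2R,3R)-3,5,7-trihydroxy-2-(4-hydroxyphenyl)-6,8-bis(3-methylbut-2-en-1-yl)chroman-4-one (6,8-diprenylaromadendrin)
Conditions: 3 M aq HCl, MeOH, 45 °C
Reagents that add atoms: none
Why: Hydrolysis of aryl MOM acetals in aqueous methanolic HCl has close precedent on C-prenylated flavanones, the α-keto ketal at O3 should fall under the conditions used for acidic cleavage of butane-2,3-diacetals, and no bond at C2 or C3 is touched, so the (2R,3R) configuration is kept.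

**Compound list**

1 | resorcinol (benzene-1,3-diol) | Oc1cccc(O)c1 | starting material
2 | 1,3-bis(methoxymethoxy)benzene | COCOc1cccc(OCOC)c1 | intermediate
3 | [2,6-bis(methoxymethoxy)phenyl]lithium | [Li]c1c(OCOC)cccc1OCOC | intermediate
4 | 1,3-bis(methoxymethoxy)-2-(3-methylbut-2-en-1-yl)benzene | COCOc1cccc(OCOC)c1CC=C(C)C | intermediate
5 | 2-[3,5-bis(methoxymethoxy)-4-(3-methylbut-2-en-1-yl)phenyl]-4,4,5,5-tetramethyl-1,3,2-dioxaborolane | COCOc1cc(B2OC(C)(C)C(C)(C)O2)cc(OCOC)c1CC=C(C)C | intermediate
6 | 3,5-bis(methoxymethoxy)-4-(3-methylbut-2-en-1-yl)phenol | COCOc1cc(O)cc(OCOC)c1CC=C(C)C | intermediate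
7 | 3,5-bis(methoxymethoxy)-4-(3-methylbut-2-en-1-yl)phenyl N,N-diethylcarbamate | CCN(CC)C(=O)Oc1cc(OCOC)c(CC=C(C)C)c(OCOC)c1 | intermediate
8 | 2-lithio derivative of 7 | CCN(CC)C(=O)Oc1cc(OCOC)c(CC=C(C)C)c(OCOC)c1[Li] | intermediate
9 | 3,5-bis(methoxymethoxy)-4-(3-methylbut-2-en-1-yl)-2-(trimethylsilyl)phenyl N,N-diethylcarbamate | CCN(CC)C(=O)Oc1cc(OCOC)c(CC=C(C)C)c(OCOC)c1[Si](C)(C)C | intermediate
10 | 6-lithio derivative of 9 | CCN(CC)C(=O)Oc1c([Li])c(OCOC)c(CC=C(C)C)c(OCOC)c1[Si](C)(C)C | intermediate
11 | 6-cuprio derivative of 9 (arylcopper) | CCN(CC)C(=O)Oc1c([Cu])c(OCOC)c(CC=C(C)C)c(OCOC)c1[Si](C)(C)C | intermediate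
12 | 3,5-bis(methoxymethoxy)-2,4-bis(3-methylbut-2-en-1-yl)-6-(trimethylsilyl)phenyl N,N-diethylcarbamate | CCN(CC)C(=O)Oc1c(CC=C(C)C)c(OCOC)c(CC=C(C)C)c(OCOC)c1[Si](C)(C)C | intermediate
13 | 3,5-bis(methoxymethoxy)-2,4-bis(3-methylbut-2-en-1-yl)-6-(trimethylsilyl)phenol | Oc1c(CC=C(C)C)c(OCOC)c(CC=C(C)C)c(OCOC)c1[Si](C)(C)C | intermediate
14 | 3,5-bis(methoxymethoxy)-2,4-bis(3-methylbut-2-en-1-yl)-6-(trimethylsilyl)phenyl trifluoromethanesulfonate | O=S(=O)(Oc1c(CC=C(C)C)c(OCOC)c(CC=C(C)C)c(OCOC)c1[Si](C)(C)C)C(F)(F)F | intermediate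
15 | (S)-3-chloropropane-1,2-diol | OC[C@H](O)CCl | starting material
16 | (2S,3S,5S)-5-(chloromethyl)-2,3-dimethoxy-2,3-dimethyl-1,4-dioxane | ClC[C@@H]1CO[C@](C)(OC)[C@@](C)(OC)O1 | intermediate
17 | (2S,3S)-2,3-dimethoxy-2,3-dimethyl-5-methylidene-1,4-dioxane | C=C1CO[C@](C)(OC)[C@@](C)(OC)O1 | intermediate
18 | spiro-1,2,4-trioxolane (secondary ozonide) of 17, spiro centre unassigned | C1OOC2(O1)CO[C@](C)(OC)[C@@](C)(OC)O2 | intermediate
19 | (5S,6S)-5,6-dimethoxy-5,6-dimethyl-1,4-dioxan-2-one | O=C1CO[C@](C)(OC)[C@@](C)(OC)O1 | intermediate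
20 | 4-(methoxymethoxy)benzaldehyde | COCOc1ccc(C=O)cc1 | starting material
21 | lithium enolate of 19 | [Li]OC1=CO[C@](C)(OC)[C@@](C)(OC)O1 | intermediate
22 | lithium aldolate (O-lithio form of 23) | O=C1[C@@H]([C@H](O[Li])c2ccc(OCOC)cc2)O[C@](C)(OC)[C@@](C)(OC)O1 | intermediate
23 | (3R,5S,6S)-3-{(R)-hydroxy[4-(methoxymethoxy)phenyl]methyl}-5,6-dimethoxy-5,6-dimethyl-1,4-dioxan-2-one | O=C1[C@@H]([C@H](O)c2ccc(OCOC)cc2)O[C@](C)(OC)[C@@](C)(OC)O1 | intermediate
24 | (3R,5S,6S)-5,6-dimethoxy-3-{(R)-[4-(methoxymethoxy)phenyl][(trimethylsilyl)oxy]methyl}-5,6-dimethyl-1,4-dioxan-2-one | O=C1[C@@H]([C@H](O[Si](C)(C)C)c2ccc(OCOC)cc2)O[C@](C)(OC)[C@@](C)(OC)O1 | intermediate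
25 | potassium alkoxide from 24 | O=C1[C@@H]([C@H]([O-])c2ccc(OCOC)cc2)O[C@](C)(OC)[C@@](C)(OC)O1.[K+] | intermediate
26 | 3,5-bis(methoxymethoxy)-4,6-bis(3-methylbut-2-en-1-yl)benzyne (triple bond C4a≡C8a) | C1#CC(OCOC)=C(CC=C(C)C)C(OCOC)=C1CC=C(C)C | intermediate
27 | aryl anion formed by O-arylation of 25 (charge at C4a) | O=C1[C@@H]([C@H](Oc2[c-]c(OCOC)c(CC=C(C)C)c(OCOC)c2CC=C(C)C)c2ccc(OCOC)cc2)O[C@](C)(OC)[C@@](C)(OC)O1.[K+] | intermediate
28 | ring-opened hemiketal alkoxide of the chromanone | CC(C)=CCc1c(OCOC)c(CC=C(C)C)c2c(c1OCOC)C(=O)[C@H](O[C@](C)(OC)[C@@](C)(OC)[O-])[C@@H](c1ccc(OCOC)cc1)O2.[K+] | intermediate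
29 | (2R,3R)-3-{[(2S)-2-methoxy-3-oxobutan-2-yl]oxy}-5,7-bis(methoxymethoxy)-2-[4-(methoxymethoxy)phenyl]-6,8-bis(3-methylbut-2-en-1-yl)chroman-4-one | CC(C)=CCc1c(OCOC)c(CC=C(C)C)c2c(c1OCOC)C(=O)[C@H](O[C@](C)(OC)C(C)=O)[C@@H](c1ccc(OCOC)cc1)O2 | intermediate
30 | (2R,3R)-3,5,7-trihydroxy-2-(4-hydroxyphenyl)-6,8-bis(3-methylbut-2-en-1-yl)chroman-4-one (6,8-diprenylaromadendrin) | CC(C)=CCc1c(O)c(CC=C(C)C)c2c(c1O)C(=O)[C@H](O)[C@@H](c1ccc(O)cc1)O2 | target

**Step count and risk**

Total step count: 15. Longest linear sequence: 10 (steps 1–8, 14, 15, from resorcinol). The second branch has 5 steps (9–13) before the union.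

Steps most likely to fail:

**1. Step 14 (Proposed new method).**
- What may go wrong:
  - retro-aldol fragmentation of the freed alkoxide before it meets the aryne, with loss of diastereomeric purity on re-addition;
  - premature opening of the lactone by alkoxide or methoxide;
  - proton capture by the aryl anion before acyl transfer;
  - entry of the nucleophile at the aryne carbon beside OMOM;
  - ene-type consumption of the aryne by prenyl groups;
  - base-induced ring opening at C2 of the product.
- Fallback (known chemistry), from 14 and 20 back to the route at 30. Doebner–Knoevenagel condensation of 20 with malonic acid (pyridine, piperidine, 90 °C) gives (E)-4-(methoxymethoxy)cinnamic acid F1. The aryne released from 14 with CsF in hot THF adds this acid across its C–O bond. This is the known carboxylic acid addition to arynes that gives o-hydroxyaryl ketones, under the same control by C5–OMOM, and it gives the 2'-hydroxychalcone F2. MOMCl/NaH in DMF caps the chelated phenol to give the tetra-MOM chalcone F3. Juliá–Colonna epoxidation (poly-L-leucine, urea·H2O2, DBU, THF) gives the (αR,βS)-epoxychalcone F4. Methanolic HCl then removes the MOM groups, and one of the two equivalent freed ortho-phenols opens the epoxide at the benzylic carbon with inversion (6-endo) to give 30.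

**2. Step 15.**
- What may go wrong:
  - acid-induced cyclisation of a prenyl group onto a freed neighbouring phenol;
  - slow cleavage of the α-keto ketal that forces longer acid contact;
  - epimerisation through opening of ring C at C2 once the 4'-hydroxyl is free.
- Fallback, from 29 back to 30, is a two-stage release without mineral acid. Condensation of the methyl ketone of the ketal side chain with 1,2-diaminobenzene (cat. AcOH, EtOH, 40 °C) carries the butanedione unit off as an aromatic quinoxaline. This frees the 3-hydroxyl and gives the tri-MOM dihydroflavonol F5. TMSOTf/2,2'-bipyridyl (MeCN, 0 °C → rt) then exchanges the aryl MOM acetals for silyl ethers through bipyridinium salts, giving the tetrakis(trimethylsilyl) ether F6. Water at neutral pH hydrolyses F6 to 30.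

**3. Step 6.**
- What may go wrong:
  - competing deprotonation of the allylic-benzylic CH2 of the resident prenyl group;
  - anionic ortho-Fries migration of the carbamoyl group before transmetalation;
  - capture of prenyl bromide at its tertiary end.
- Fallback, from 9 back to the route at 13, uses no metalation in the presence of a prenyl group. LiAlH4 (THF, reflux) cleaves the carbamate of 9 to the o-silylphenol F7. O-alkylation with 3-chloro-3-methylbut-1-yne (CuCl2 cat., DBU, MeCN, 0 °C) gives the 1,1-dimethylpropargyl ether F8. Lindlar semihydrogenation (Pd/CaCO3–Pb(OAc)2, quinoline, H2) gives the 1,1-dimethylallyl ether F9. Aromatic Claisen rearrangement (toluene, 110 °C) can reach only the one free ortho carbon and delivers the linear prenyl group, giving phenol 13, so step 7 is also saved.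

**Further compounds**

F1 | step 14 | (E)-3-[4-(methoxymethoxy)phenyl]prop-2-enoic acid | COCOc1ccc(/C=C/C(=O)O)cc1
F2 | step 14 | (E)-1-[2-hydroxy-4,6-bis(methoxymethoxy)-3,5-bis(3-methylbut-2-en-1-yl)phenyl]-3-[4-(methoxymethoxy)phenyl]prop-2-en-1-one | COCOc1ccc(/C=C/C(=O)c2c(O)c(CC=C(C)C)c(OCOC)c(CC=C(C)C)c2OCOC)cc1
F3 | step 14 | (E)-3-[4-(methoxymethoxy)phenyl]-1-[2,4,6-tris(methoxymethoxy)-3,5-bis(3-methylbut-2-en-1-yl)phenyl]prop-2-en-1-one | COCOc1ccc(/C=C/C(=O)c2c(OCOC)c(CC=C(C)C)c(OCOC)c(CC=C(C)C)c2OCOC)cc1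
F4 | step 14 | {(2R,3S)-3-[4-(methoxymethoxy)phenyl]oxiran-2-yl}[2,4,6-tris(methoxymethoxy)-3,5-bis(3-methylbut-2-en-1-yl)phenyl]methanone | O=C(c1c(OCOC)c(CC=C(C)C)c(OCOC)c(CC=C(C)C)c1OCOC)[C@@H]1O[C@H]1c1ccc(OCOC)cc1
F5 | step 15 | (2R,3R)-3-hydroxy-5,7-bis(methoxymethoxy)-2-[4-(methoxymethoxy)phenyl]-6,8-bis(3-methylbut-2-en-1-yl)chroman-4-one | CC(C)=CCc1c(OCOC)c(CC=C(C)C)c2c(c1OCOC)C(=O)[C@H](O)[C@@H](c1ccc(OCOC)cc1)O2
F6 | step 15 | (2R,3R)-6,8-bis(3-methylbut-2-en-1-yl)-3,5,7-tris[(trimethylsilyl)oxy]-2-{4-[(trimethylsilyl)oxy]phenyl}chroman-4-one | CC(C)=CCc1c(O[Si](C)(C)C)c(CC=C(C)C)c2c(c1O[Si](C)(C)C)C(=O)[C@H](O[Si](C)(C)C)[C@@H](c1ccc(O[Si](C)(C)C)cc1)O2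
F7 | step 6 | 3,5-bis(methoxymethoxy)-4-(3-methylbut-2-en-1-yl)-2-(trimethylsilyl)phenol | Oc1cc(OCOC)c(CC=C(C)C)c(OCOC)c1[Si](C)(C)C
F8 | step 6 | [2,6-bis(methoxymethoxy)-3-(3-methylbut-2-en-1-yl)... written as 1-(2-methylbut-3-yn-2-yloxy)-3,5-bis(methoxymethoxy)-4-(3-methylbut-2-en-1-yl)-2-(trimethylsilyl)benzene | C#CC(C)(C)Oc1cc(OCOC)c(CC=C(C)C)c(OCOC)c1[Si](C)(C)C
F9 | step 6 | 1-(2-methylbut-3-en-2-yloxy)-3,5-bis(methoxymethoxy)-4-(3-methylbut-2-en-1-yl)-2-(trimethylsilyl)benzene | C=CC(C)(C)Oc1cc(OCOC)c(CC=C(C)C)c(OCOC)c1[Si](C)(C)C
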